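**Retrosynthetic overview**

1. Numbering: ring C1–C6, with C1 the quaternary carbinol carbon carrying the C7H2OBz arm, C2 and C3 the acetoxy carbons, C4=C5 the alkene and C6 the free CHOH; α is the face of the C1–O bond. The plan rests on the unit O–C6–C1(–O)–C7–O: ring carbon C1 holds an oxygen and the C7 carbon and sits beside the oxygenated C6, which is salicyl alcohol whose benzylic oxygen has bonded to its own ipso carbon.
2. C7–OBz is cut last: benzoic acid opens a C1/C7 spiro-oxirane at C7 under direction of the cis C6–OH, which comes from the C6 ketone by hydride addition anti to the oxirane oxygen.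
3. The 2α,3β-diacetate is cut to a C2–C3 oxirane on the α face, opened at the allylic C3 by acetic acid and then acetylated at C2–OH.
4. Key disconnection: the (S)-spiro-epoxy dienone is traced to salicyl alcohol by an enantioselective dearomatising spiro-epoxidation with a chiral ArI(OAc)2 oxidant, which forms the C1–O bond, the oxirane ring and the stereocentre C1 in one step.
5. Ring order: the carbocycle comes from the arene; spiro-oxirane (step 2), then fused C2–C3 oxirane (step 3); the fused oxirane is opened in step 4 and the spiro-oxirane in step 7.

Key step: step 2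

Remarks on the chemistry:
- Assumption: the sense of induction of the lactamide reagent at C1 cannot be predicted with confidence. The (R,R) reagent is written as the one that gives the (S)-dienone; the (S,S) reagent, made the same way from the antipodal aryl iodide, would be used if induction proves opposite.
- Descriptors are given in the target numbering above. The label at C1 changes (S in 6, R in 7, 8 and 10, S in 11 and 13) only because neighbour priorities change; the geometry at C1 is not altered after step 2.

**Step 1**
Reactants: 1 (2R,2'R)-2,2'-[(2-iodo-1,3-phenylene)bis(oxy)]bis[N-(2,4,6-trimethylphenyl)propanamide] (C2-symmetric lactamide aryl iodide); 2 acetic acid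
Product: 3 (2R,2'R)-2,2'-{[2-(diacetoxyiodo)-1,3-phenylene]bis(oxy)}bis[N-(2,4,6-trimethylphenyl)propanamide], the chiral ArI(OAc)2 oxidant
Conditions: AcOOH (ca. 35% in AcOH, 1.3 equiv), AcOH, 30 °C; evaporation, trituration with Et2O
Reagents that add atoms: peracetic acid CC(=O)OO; acetic acid (2) CC(=O)O
Why: Peracid oxidation of an aryl iodide in acetic acid (monovalent to trivalent iodine) is the standard preparation of ArI(OAc)2 reagents; the lactamide stereocentres are remote and untouched and no stereocentre is formed.

**Step 2**
Reactants: 4 salicyl alcohol (2-(hydroxymethyl)phenol); 3 chiral ArI(OAc)2 oxidant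
Product: 6 (3S)-1-oxaspiro[2.5]octa-5,7-dien-4-one, via acetoxy(aryl)iodanyl phenoxide 5 (not isolated)
Conditions: 3 (1.1 equiv), CH2Cl2/(CF3)2CHOH 10:1, 0.02 M, −40 °C; cold filtration through a short SiO2 pad (CH2Cl2) to hold back 1 and AcOH; filtrate of 6 kept at −40 °C and used at once
Reagents that add atoms: none
Why: Proposed new method: ligand exchange places the phenolic oxygen of 4 on the trivalent iodine of 3 (intermediate 5); as the aryl iodide 1 and acetate leave, the ortho carbon C1 turns electrophilic and the hydroxymethyl oxygen bonds to it, which creates the C1–O bond, the oxirane, the C6 ketone and the C2–C5 diene in one event. The closest known reactions are the racemic Adler–Becker oxidation of 2-hydroxybenzyl alcohols with NaIO4 and the enantioselective dearomatising spirocyclisations of phenols with chiral lactate-derived aryl iodine reagents (trivalent iodine); an enantioselective oxirane-forming variant has not been shown. The oxirane closes in the 3-exo-trig mode, the breaking C1=C6 π bond lying outside the new ring. C1 is the only new stereocentre and, the substrate being achiral, it is set by the reagent: while the phenoxide is still bound to iodine the two lactamide arms should shield one face of C1, so that the CH2OH group swings to the other. The step needs ipso attack at C1 in preference to acetate capture at the para carbon C3 and to oxidation of the benzylic alcohol; the ortho hydroxymethyl group, held three atoms from the iodine-bound oxygen, together with the weakly nucleophilic medium should secure this, and the low temperature and dilution should hold back Diels–Alder dimerisation of 6.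

**Step 3**
Reactants: 6 (3S)-1-oxaspiro[2.5]octa-5,7-dien-4-one (cold filtrate from step 2)
Product: 7 (1R,2R,3R)-bis-epoxy enone, spiro[7-oxabicyclo[4.1.0]hept-4-ene-2,2'-oxiran]-3-one with both oxirane oxygens on the α face
Conditions: methyl(trifluoromethyl)dioxirane (ca. 0.5 M in CF3COCH3, 1.2 equiv), CH2Cl2, −40 °C; concentration below 0 °C, chromatography
Reagents that add atoms: methyl(trifluoromethyl)dioxirane CC1(OO1)C(F)(F)F
Why: Electrophilic dioxirane epoxidation of a 2,4-dienone takes the γ,δ-alkene C2=C3, the one remote from the carbonyl, and should be fast enough at −40 °C to outrun dimerisation; oxygen should add to the face that carries the spiro-oxirane oxygen because the oxirane CH2 screens the other face, which sets C2 and C3 with both C–O bonds cis to C1–O.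

**Step 4**
Reactants: 7 bis-epoxy enone; 2 acetic acid
Product: 8 (1R,2R,3S)-3β-acetoxy-2α-hydroxy spiro-epoxy enone (C1/C7 oxirane intact, C4=C5, C6=O)
Conditions: AcOH, NaOAc (2 equiv), 45 °C
Reagents that add atoms: acetic acid (2) CC(=O)O
Why: Acetolysis of a vinyl oxirane by SN2 attack at the allylic γ-carbon C3 with inversion: C2 is neopentyl-like and the spiro-oxirane, whose tertiary carbon is α to the ketone, resists acid, so acetate should enter C3 on the β face and leave the C2 hydroxyl α; C1 carries no hydrogen, which closes the usual aromatisation path of epoxy enones.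

**Step 5**
Reactants: 8 hydroxy acetate; 9 acetic anhydride
Product: 10 (1R,2R,3S)-2α,3β-diacetoxy spiro-epoxy enone
Conditions: Ac2O (1.5 equiv), pyridine (3 equiv), DMAP (5 mol %), CH2Cl2, 0 °C
Reagents that add atoms: acetic anhydride (9) CC(=O)OC(C)=O
Why: DMAP-catalysed acetylation of a secondary alcohol, run cold and briefly so that the γ-hydrogen of the enone is not removed; no stereocentre is touched, and any acetyl migration between O2 and O3 in 8 is without consequence because both end as acetates.

**Step 6**
Reactants: 10 diacetoxy spiro-epoxy enone
Product: 11 (1S,2R,3S,6S)-2α,3β-diacetoxy-6α-hydroxy spiro-epoxide (C1/C7 oxirane with oxygen α, C4=C5)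
Conditions: NaBH4 (1 equiv), CeCl3·7H2O (1.1 equiv), MeOH, −78 °C; aq. NH4Cl
Reagents that add atoms: none
Why: Luche 1,2-reduction of an enone; hydride should attack C6 anti to the C1–O bond of the neighbouring oxirane (polar Felkin–Anh control, reinforced by CeCl3 bridging the carbonyl and oxirane oxygens on the α face), which gives the 6α-alcohol cis to the oxirane oxygen, and the ketone is reduced before any carboxylate base meets the base-labile acetoxy enone.

**Step 7**
Reactants: 11 epoxy alcohol; 12 benzoic acid
Product: 13 target, (1S,2R,3S,6S)-1-(benzoyloxymethyl)cyclohex-4-ene-1,2,3,6-tetrol 2,3-diacetate, equal to [(1S,2S,5S,6R)-5,6-diacetoxy-1,2-dihydroxycyclohex-3-en-1-yl]methyl benzoate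
Conditions: PhCO2H (2 equiv), Ti(OiPr)4 (1.5 equiv), CH2Cl2, 0 °C to rt; aq. tartaric acid
Reagents that add atoms: benzoic acid (12) OC(=O)c1ccccc1
Why: Ti(OiPr)4-mediated opening of a 2,3-epoxy alcohol by a carboxylic acid at the distal carbon: titanium binds the cis C6 hydroxyl and the oxirane oxygen and benzoate attacks the primary C7 in an SN2 manner, so the C1–O bond, and with it the C1 configuration, stays intact and the tertiary C1–OH is set free.

**Compound list**

1 | (2R,2'R)-2,2'-[(2-iodo-1,3-phenylene)bis(oxy)]bis[N-(2,4,6-trimethylphenyl)propanamide] | C[C@@H](Oc1cccc(O[C@H](C)C(=O)Nc2c(C)cc(C)cc2C)c1I)C(=O)Nc1c(C)cc(C)cc1C | starting material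
2 | acetic acid | CC(=O)O | starting material
3 | (2R,2'R)-2,2'-{[2-(diacetoxyiodo)-1,3-phenylene]bis(oxy)}bis[N-(2,4,6-trimethylphenyl)propanamide] | C[C@@H](Oc1cccc(O[C@H](C)C(=O)Nc2c(C)cc(C)cc2C)c1I(OC(C)=O)OC(C)=O)C(=O)Nc1c(C)cc(C)cc1C | intermediate
4 | salicyl alcohol | OCc1ccccc1O | starting material
5 | acetoxy(aryl)iodanyl phenoxide: 3 with one acetate replaced by the phenolic oxygen of 4 | C[C@@H](Oc1cccc(O[C@H](C)C(=O)Nc2c(C)cc(C)cc2C)c1I(OC(C)=O)Oc1ccccc1CO)C(=O)Nc1c(C)cc(C)cc1C | intermediate
6 | (3S)-1-oxaspiro[2.5]octa-5,7-dien-4-one | O=C1C=CC=C[C@]12CO2 | intermediate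
7 | (1R,2R,3R)-bis-epoxy enone, both oxirane oxygens α | O=C1C=C[C@H]2O[C@H]2[C@]12CO2 | intermediate
8 | (1R,2R,3S)-3β-acetoxy-2α-hydroxy spiro-epoxy enone | CC(=O)O[C@H]1C=CC(=O)[C@@]2(CO2)[C@@H]1O | intermediate
9 | acetic anhydride | CC(=O)OC(C)=O | starting material
10 | (1R,2R,3S)-2α,3β-diacetoxy spiro-epoxy enone | CC(=O)O[C@H]1C=CC(=O)[C@@]2(CO2)[C@@H]1OC(C)=O | intermediate
11 | (1S,2R,3S,6S)-2α,3β-diacetoxy-6α-hydroxy spiro-epoxide | CC(=O)O[C@H]1C=C[C@H](O)[C@@]2(CO2)[C@@H]1OC(C)=O | intermediate
12 | benzoic acid | OC(=O)c1ccccc1 | starting material
13 | [(1S,2S,5S,6R)-5,6-diacetoxy-1,2-dihydroxycyclohex-3-en-1-yl]methyl benzoate | CC(=O)O[C@H]1C=C[C@H](O)[C@@](O)(COC(=O)c2ccccc2)[C@@H]1OC(C)=O | target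

**Step count**

Total step count: 7.
Longest linear sequence: 7 steps (steps 1 to 7), running from the aryl iodide 1 through the oxidant 3, which is consumed in step 2, to 13. Salicyl alcohol 4 enters this sequence at step 2.

**Steps most likely to fail**

Step 2. What may go wrong: loss of face control at C1 if the phenoxide leaves the chiral iodine before the C1–O bond forms, capture of the activated ring at the para carbon C3 by acetate, and Diels–Alder dimerisation while the oxidation is still running. The fallback uses known chemistry and replaces asymmetric induction by a racemic dearomatisation followed by resolution. It sets out from 4, which NaIO4 in H2O/MeCN at 0 °C should convert by the classical Adler–Becker oxidation into racemic 1-oxaspiro[2.5]octa-5,7-dien-4-one F1. The cold CH2Cl2 extract is epoxidised at once with the dioxirane of step 3 to the racemic bis-epoxy enone F2. This is resolved by preparative chromatography on a chiral stationary phase (amylose tris(3,5-dimethylphenylcarbamate)). The wanted antipode is 7, where the route is rejoined; the unwanted antipode, the enantiomer of 7 F3, is set aside.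

Step 3. What may go wrong: dimerisation of 6 outrunning oxygen transfer, oxygen transfer to the β face if lone-pair repulsion from the spiro-oxirane oxygen overrides the steric bias, or a second epoxidation at C4=C5. The fallback sets out from 6 and returns at 7, with face control handed from the substrate to a chiral catalyst. It is a Jacobsen–Katsuki epoxidation of the cis-disubstituted conjugated alkene C2=C3 with chloro[N,N'-bis(3,5-di-tert-butylsalicylidene)cyclohexane-1,2-diaminato]manganese (trivalent manganese, catalytic, the (R,R) or (S,S) antipode whose preference matches the α face), mCPBA and N-methylmorpholine N-oxide in CH2Cl2 at −78 °C. Oxygen transfer under these conditions is fast enough for a labile diene. This fallback makes no compound outside the list (F0).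

Step 4. What may go wrong: competing attack of acetate on C7 of the spiro-oxirane, attack at C2 instead of C3 (which would invert the wrong centre), or slow opening with decomposition of the epoxy enone on warming. The fallback sets out from 6 and returns at 8 without any oxirane opening. OsO4 with TMEDA in CH2Cl2 at −78 °C, followed by cleavage of the osmate ester with aqueous Na2SO3, should dihydroxylate the electron-richer C2=C3 bond from the α face to the 2α,3α-dihydroxy spiro-epoxy enone F4. A Mitsunobu reaction (PPh3, DIAD, AcOH, THF, 0 °C) at the allylic C3 hydroxyl, the C2 hydroxyl being neopentyl-like, should then install the 3β-acetate with inversion and give 8.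

**Further compounds**

F1 | step 2 | racemic 1-oxaspiro[2.5]octa-5,7-dien-4-one | O=C1C=CC=CC12CO2
F2 | step 2 | racemic bis-epoxy enone (racemate of 7) | O=C1C=C[C@H]2O[C@H]2[C@]12CO2.O=C1C=C[C@@H]2O[C@@H]2[C@@]12CO2
F3 | step 2 | enantiomer of 7 | O=C1C=C[C@@H]2O[C@@H]2[C@@]12CO2
F0 | step 3 | none | none
F4 | step 4 | 2α,3α-dihydroxy spiro-epoxy enone | O[C@@H]1C=CC(=O)[C@@]2(CO2)[C@@H]1O
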